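Everything rests on disconnecting the bond between C6 of ring A and the benzylic CH2 (made as CH=, saturated later) of the dimethylpyran ring fused at O5/C6. This bond is formed, and the pyran ring closed, by a gold-catalysed 6-endo-dig hydroarylation of an aryl 1,1-dimethylpropargyl ether; the precursor is a phloroacetophenone whose future O5 carries CMe2C≡CH and whose future O7 is benzylated. The step exploits that C6 is the only unsubstituted carbon ortho to O5 (the other is the acyl-bearing C4a) and is activated by O5, O7 and O1, so regiochemistry is built in and C6 is blocked. A Nenitzescu-type quinone annulation assembles rings C, D and B, and a terminal Claisen rearrangement sets the C8 prenyl group.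

Key step: step 3

Remark: locants follow isoflavone numbering (ring C: O1, C2, C3, C4; ring A: C4a to C8a; ring B: C1' to C6'; ring D: the furan closed by the C2–O–C2' bridge); O5, O7 and so on mean the oxygen on the carbon of that number.
Remark: the target has no stereocentre, so no stereocontrol is needed; tert-butyl 2-methylbut-3-en-2-yl carbonate is taken as a purchasable reagent.

Step 1
Reactants: 1 2,4,6-trihydroxyacetophenone
Product: 2 1-[4-(benzyloxy)-2,6-dihydroxyphenyl]ethan-1-one
Conditions: BnBr (1.0 equiv), K2CO3, DMF, 0 °C to rt
Reagents that add atoms: benzyl bromide, BrCc1ccccc1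
Why: Williamson etherification; the 4-OH, para to the acetyl group, is the most acidic and least hindered hydroxyl, while the two ortho hydroxyls are hydrogen-bonded to or shielded by the acetyl group, so one equivalent of halide should alkylate O4 first.

Step 2
Reactants: 2 1-[4-(benzyloxy)-2,6-dihydroxyphenyl]ethan-1-one
Product: 3 1-{4-(benzyloxy)-2-hydroxy-6-[(2-methylbut-3-yn-2-yl)oxy]phenyl}ethan-1-one
Conditions: 3-chloro-3-methylbut-1-yne, K2CO3, KI, CuI (cat.), acetone, reflux
Reagents that add atoms: 3-chloro-3-methylbut-1-yne, CC(C)(Cl)C#C
Why: Copper-assisted Williamson-type O-propargylation of one of the two equivalent ortho hydroxyls; after the first alkylation the remaining hydroxyl is locked in a hydrogen bond to the acetyl oxygen and is hindered, so the reaction should stop at the monoether.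

Step 3
Reactants: 3 1-{4-(benzyloxy)-2-hydroxy-6-[(2-methylbut-3-yn-2-yl)oxy]phenyl}ethan-1-one
Product: 4 1-[5-(benzyloxy)-7-hydroxy-2,2-dimethyl-2H-chromen-8-yl]ethan-1-one
Conditions: Ph3PAuNTf2 (3 mol%, monovalent gold), CH2Cl2, rt
Reagents that add atoms: none
Why: The cationic gold complex binds the terminal alkyne of 3 as a π-acid, and the arene carbon between the propargyloxy and benzyloxy carbons (future C6 of ring A) attacks the terminal alkyne carbon anti to gold; rearomatisation and protodeauration of the vinylgold species release the 2H-chromene 4 and the catalyst. The closest known reaction type is the gold-catalysed intramolecular hydroarylation of aryl propargyl ethers with terminal alkynes to 2H-chromenes. The pyran ring closes in the 6-endo-dig mode, and the new C–C bond is the ring-closing bond. No stereocentre is formed. The step needs selectivity for one ortho carbon and for 6-endo over 5-exo attack: the ether oxygen has only one unsubstituted ortho neighbour (the other carries the acetyl group), that carbon is activated by two ortho oxygens and one para oxygen, and the gem-dimethyl group and the unsubstituted alkyne terminus steer attack to the terminal carbon. The free phenol is held in a hydrogen bond to the acetyl oxygen and cannot reach the alkyne, so O-cyclisation should not compete.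

Step 4
Reactants: 4 1-[5-(benzyloxy)-7-hydroxy-2,2-dimethyl-2H-chromen-8-yl]ethan-1-one
Product: 5 (E)-1-[5-(benzyloxy)-7-hydroxy-2,2-dimethyl-2H-chromen-8-yl]-3-(dimethylamino)prop-2-en-1-one
Conditions: DMF-DMA, toluene, 90 °C
Reagents that add atoms: N,N-dimethylformamide dimethyl acetal, COC(OC)N(C)C
Why: Enaminone formation by condensation of the methyl ketone with the amide acetal; the chelated phenol should not be methylated and the E-enaminone is the thermodynamic isomer.

Step 5
Reactants: 6 2,5-dimethoxyphenol
Product: 7 5,8-dimethoxy-2,2-dimethyl-2H-chromene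
Conditions: 3-methylbut-2-enal, PhB(OH)2, AcOH, toluene, reflux (Dean–Stark)
Reagents that add atoms: 3-methylbut-2-enal, CC(C)=CC=O
Why: Phenylboronic acid-templated ortho-condensation of a phenol with an enal, in which the benzodioxaborin fragments to an ortho-quinone methide that closes by oxa-6π electrocyclisation; C6 is the only free ortho carbon of 6.

Step 6
Reactants: 7 5,8-dimethoxy-2,2-dimethyl-2H-chromene
Product: 8 2,2-dimethyl-2H-chromene-5,8-dione
Conditions: (NH4)2Ce(NO3)6, MeCN–H2O, 0 °C
Reagents that add atoms: water, O
Why: Oxidative demethylation of a para-dimethoxyarene to the para-quinone by the tetravalent cerium salt, the quinone oxygens coming from water.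

Step 7
Reactants: 5 (E)-enaminone; 8 2,2-dimethyl-2H-chromene-5,8-dione
Product: 10 7-O-benzyl bis(chromene) coumaronochromone, via aroylbenzofuranol 9 (not isolated)
Conditions: AcOH, rt; then DDQ, 1,4-dioxane, rt
Reagents that add atoms: none
Why: Nenitzescu-type benzofuran synthesis followed by dehydrogenative C–O cyclisation: the nucleophilic α-carbon of 5 should add to C6 of quinone 8 (β to the C8 carbonyl, because the C5 carbonyl is a vinylogous ester deactivated by the pyran oxygen, the regiochemistry known for 2-alkoxy-1,4-benzoquinones), the C5 hydroquinone hydroxyl then condenses on the iminium carbon with loss of dimethylamine to give 9, and DDQ closes the chelated phenol oxygen onto furan C2, the same ring closure by which 2'-hydroxyisoflavones are oxidised to coumaronochromones.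

Step 8
Reactants: 10 7-O-benzyl bis(chromene) coumaronochromone
Product: 11 7,5'-dihydroxy bis(dihydropyrano) coumaronochromone
Conditions: H2 (1 atm), Pd/C, EtOAc–MeOH, rt
Reagents that add atoms: none
Why: Heterogeneous catalytic hydrogenation should saturate both styrene-type pyran alkenes (bringing the key-step carbon to its CH2 level) and hydrogenolyse the benzyl ether in one operation, while the aromatic benzofurochromenone core is inert.

Step 9
Reactants: 11 7,5'-dihydroxy bis(dihydropyrano) coumaronochromone
Product: 12 7-O-(2-methylbut-3-en-2-yl) ether of 11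
Conditions: tert-butyl 2-methylbut-3-en-2-yl carbonate, Pd(PPh3)4 (5 mol%, zerovalent palladium), THF, 0 °C
Reagents that add atoms: tert-butyl 2-methylbut-3-en-2-yl carbonate, CC(C)(C)OC(=O)OC(C)(C)C=C
Why: Tsuji–Trost O-allylation through the 1,1-dimethyl-π-allyl palladium cation, which under kinetic conditions should give the tertiary (branched) aryl ether; the 7-OH, a vinylogous acid para to the C4 carbonyl, is far more acidic than the 5'-OH and should react selectively.

Step 10
Reactants: 12 7-O-(2-methylbut-3-en-2-yl) ether of 11
Product: 13 CNP0081329.0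
Conditions: N,N-diethylaniline, 130 °C
Reagents that add atoms: none
Why: Aromatic Claisen rearrangement ([3,3]) of the 1,1-dimethylallyl ether; C6 is blocked by the pyran ring, so the allyl terminus should be delivered to C8 with allylic inversion to give the linear prenyl group, and tautomerisation restores the 7-OH.

Compound list
1 | 2,4,6-trihydroxyacetophenone | CC(=O)c1c(O)cc(O)cc1O | starting material
2 | 1-[4-(benzyloxy)-2,6-dihydroxyphenyl]ethan-1-one | CC(=O)c1c(O)cc(OCc2ccccc2)cc1O | intermediate
3 | 1-{4-(benzyloxy)-2-hydroxy-6-[(2-methylbut-3-yn-2-yl)oxy]phenyl}ethan-1-one | CC(=O)c1c(O)cc(OCc2ccccc2)cc1OC(C)(C)C#C | intermediate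
4 | 1-[5-(benzyloxy)-7-hydroxy-2,2-dimethyl-2H-chromen-8-yl]ethan-1-one | CC(=O)c1c(O)cc(OCc2ccccc2)c2C=CC(C)(C)Oc12 | intermediate
5 | (E)-1-[5-(benzyloxy)-7-hydroxy-2,2-dimethyl-2H-chromen-8-yl]-3-(dimethylamino)prop-2-en-1-one | CN(C)/C=C/C(=O)c1c(O)cc(OCc2ccccc2)c2C=CC(C)(C)Oc12 | intermediate
6 | 2,5-dimethoxyphenol | COc1ccc(OC)c(O)c1 | starting material
7 | 5,8-dimethoxy-2,2-dimethyl-2H-chromene | COc1ccc(OC)c2OC(C)(C)C=Cc12 | intermediate
8 | 2,2-dimethyl-2H-chromene-5,8-dione | CC1(C)C=CC2=C(O1)C(=O)C=CC2=O | intermediate
9 | aroylbenzofuranol: the aryl ketone of 4 bonded through its carbonyl to C3 of a 5-hydroxybenzofuran that carries a fused 2,2-dimethyl-2H-pyran (pyran O on benzofuran C6, CH=CH on C7) | O=C(c1coc2c1cc(O)c1OC(C)(C)C=Cc12)c1c(O)cc(OCc2ccccc2)c2C=CC(C)(C)Oc12 | intermediate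
10 | 7-O-benzyl bis(chromene) coumaronochromone: 7-(benzyloxy)-5'-hydroxy coumaronochromone with 2,2-dimethyl-2H-pyran rings fused at O5–C6 (ring A) and O4'–C3' (ring B) | O=c1c2c(oc3cc(OCc4ccccc4)c4C=CC(C)(C)Oc4c13)oc1c3C=CC(C)(C)Oc3c(O)cc12 | intermediate
11 | 7,5'-dihydroxy coumaronochromone with 2,2-dimethyl-3,4-dihydro-2H-pyran rings fused at O5–C6 and O4'–C3' (8-deprenyl target) | O=c1c2c(oc3cc(O)c4CCC(C)(C)Oc4c13)oc1c3CCC(C)(C)Oc3c(O)cc12 | intermediate
12 | 7-O-(2-methylbut-3-en-2-yl) ether of 11 | O=c1c2c(oc3cc(OC(C)(C)C=C)c4CCC(C)(C)Oc4c13)oc1c3CCC(C)(C)Oc3c(O)cc12 | intermediate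
13 | CNP0081329.0: 7,5'-dihydroxy-8-(3-methylbut-2-en-1-yl) coumaronochromone with 2,2-dimethyl-3,4-dihydro-2H-pyran rings fused at O5–C6 and O4'–C3' | O=c1c2c(oc3c(CC=C(C)C)c(O)c4CCC(C)(C)Oc4c13)oc1c3CCC(C)(C)Oc3c(O)cc12 | target

Total step count: 10.
Longest linear sequence: 8 steps (steps 1, 2, 3, 4, 7, 8, 9, 10); steps 5 and 6 form the side branch to quinone 8.

Steps most likely to fail

1. Step 7. The conjugate addition may go to the wrong quinone carbon (C7), because the vinyl group of the chromene competes with the pyran oxygen in polarising the quinone. The vinylquinone may also be consumed by cycloaddition or oligomerisation, and DDQ may over-oxidise the free para-alkoxyphenol when it is dosed into the crude mixture. The fallback sets out from 7 and 5 and comes back at 11; it saturates the ring B fragment before the coupling and isolates each stage. Chromene 7 would be hydrogenated (H2, Pd/C) to 5,8-dimethoxy-2,2-dimethylchromane F1, which (NH4)2Ce(NO3)6 would oxidise to 2,2-dimethylchromane-5,8-dione F2, a plain 2-alkoxy-3-alkyl-1,4-benzoquinone without the vinyl group. F2 and enaminone 5 in AcOH should give the isolated ring-B-saturated aroylbenzofuranol F3. Closure with DDQ on the purified phenol should give the ring-B-saturated 7-O-benzyl coumaronochromone F4, and hydrogenation of F4 under the conditions of step 8 would give 11.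

2. Step 3. The cationic gold complex may ionise the tertiary propargylic C–O bond (loss of the side chain back to 2), may be sequestered by the chelating ortho-hydroxyacetophenone, or may hydrate the alkyne with adventitious water. The fallback sets out from 3 and comes back at 4; it is a metal-free thermal cascade in N,N-diethylaniline at 180 °C. An aromatic propargyl Claisen rearrangement ([3,3]) should form the same C–C bond at the same carbon and give, after enolisation, the ortho-allenylphenol F5 (not isolated). A 1,5-hydrogen shift and oxa-6π electrocyclisation would then lead to 4.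

3. Step 9. The two phenols may not be discriminated, and the π-allyl intermediate may be captured at its primary terminus or the tertiary ether may isomerise to the linear prenyl ether. The fallback sets out from 11 and comes back at 12. The 7-OH would be alkylated with 3-chloro-3-methylbut-1-yne (K2CO3, KI, CuI, acetone), which selects the more acidic phenol under carbonate base and can only give the tertiary ether, to the 7-O-(2-methylbut-3-yn-2-yl) ether F6. Semi-hydrogenation over Pd/CaCO3 poisoned with Pb(OAc)2 and quinoline would then give 12.

Further compounds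
F1 | step 7 | 5,8-dimethoxy-2,2-dimethylchromane | COc1ccc(OC)c2OC(C)(C)CCc12
F2 | step 7 | 2,2-dimethylchromane-5,8-dione | CC1(C)CCC2=C(O1)C(=O)C=CC2=O
F3 | step 7 | ring-B-saturated aroylbenzofuranol (analogue of 9 with a dihydropyran on the benzofuran) | O=C(c1coc2c1cc(O)c1OC(C)(C)CCc12)c1c(O)cc(OCc2ccccc2)c2C=CC(C)(C)Oc12
F4 | step 7 | ring-B-saturated 7-O-benzyl coumaronochromone (analogue of 10 with a dihydropyran on ring B) | O=c1c2c(oc3cc(OCc4ccccc4)c4C=CC(C)(C)Oc4c13)oc1c3CCC(C)(C)Oc3c(O)cc12
F5 | step 3 | 1-[4-(benzyloxy)-2,6-dihydroxy-3-(3-methylbuta-1,2-dien-1-yl)phenyl]ethan-1-one | CC(=O)c1c(O)cc(OCc2ccccc2)c(C=C=C(C)C)c1O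
F6 | step 9 | 7-O-(2-methylbut-3-yn-2-yl) ether of 11 | O=c1c2c(oc3cc(OC(C)(C)C#C)c4CCC(C)(C)Oc4c13)oc1c3CCC(C)(C)Oc3c(O)cc12
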